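A small charge of single-handed free catalyst, which the added ligand binds as idle complex, works on a racemate of the two substrates, with partner charged from 4.00 mM in eta up to 400 mM in theta.

common to all: left-handed substrate 30 mM; free catalyst 3.0 mM; precatalyst 69 µM; added ligand 7.9 mM; right-handed substrate 30 mM; time 3.0 h

|  | partner |
|---|---|
| eta | 4.00 mM |
| beta | 12.0 mM |
| zeta | 40.0 mM |
| delta | 120 mM |
| theta | 400 mM |

    partner + free catalyst + left-handed substrate → free catalyst + left-handed product (k1 = 0.15 M⁻² s⁻¹)
    partner + free catalyst + right-handed substrate → free catalyst + right-handed product (k2 = 0.017 M⁻² s⁻¹)
    left-handed substrate + racemization catalyst ⇌ right-handed substrate + racemization catalyst, rate k3*[racemization catalyst]*[left-handed substrate] forward; the back reaction follows from the equilibrium constant (k3 = 0.0098 M⁻¹ s⁻¹)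
    free catalyst + added ligand ⇌ idle complex, settled at all times (K4 = 2300 M⁻¹)
    left-handed product ⇌ right-handed product (k5 = 4.3 × 10⁻⁵ s⁻¹)
    precatalyst ⇌ racemization catalyst (K6 = 140, k6 = 1.3 × 10⁻⁴ s⁻¹)

1. amount of left-handed product at the end, in percent of the left-handed substrate and right-handed substrate together charged for eta, beta, zeta, delta, theta, in this order
2. the shape of the row from first to last (rises all the way / falls all the way / rises, then falls / falls, then rises / hardly changes)

- free catalyst is single-handed; left-handed substrate and right-handed substrate are mirror images of each other, charged as a racemate, each of them at the stated concentration
- "hardly changes" means that all values lie within two and a half points (for a concentration: within two and a half percent of the largest)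
- run time (eta): 3.0 h

The carried quantity is the share of the charged partner that ends as left-handed product in the run. To reckon it we need [free catalyst], then the correction for product racemization.

Since the added ligand exceeds the catalyst, at least 4.90 mM of it stays unbound, which bounds free catalyst from above. Putting that bound back in bounds free ligand from above, and so free catalyst from below:

[free catalyst] below 0.244 mM, above 0.234 mM

The substrates start equal, so racemization moves nothing until they differ, and 0.730 % of a substrate is what it could carry across with the precatalyst counted as converted at once. We drop it. The substrate charge then cancels from the percentage for eta. With no product racemization we get an upper bound; if every left-handed product stood the full run and the right-handed one gave nothing back, we get a lower bound: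

row, eta: below 0.0792 %, above 0.0528 %

The partner itself loses 1.26 % of its charge, less than the gap between the bounds.

To tighten this, note that racemization leaves the sum of the products alone and relaxes their difference at twice its constant. With rates held steady, the left-handed product keeps a fraction

0.845

of what was made. So the partner's share, the fraction of charged partner ending as left-handed product, pseudo-first-order in partner, is 0.961 %. Its expression contains no partner charge, and for eta it gives, as a fraction of the two substrates charged, 6.40 × 10⁻⁴.

The correction appears at the top charge: in theta the left-handed substrate's exponent is 15.1 %, so its mean level is 0.928 of its charge, and theta comes to 0.0594 as the same fraction. From delta to theta the charge grows 3.33-fold against that loss, so the shape we commit to is: rises all the way.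

The forecast gave 0.064 %, 0.19 %, 0.63 %, 1.87 %, 5.9 %, and said the row rises all the way, on the ground that “Output scales nearly linearly with partner”. Its eta value lies inside our bracket.

The flasks give 0.0637 %, 0.191 %, 0.632 %, 1.87 %, 5.90 %: the row rises all the way. In eta, at 3.00 h, the left-handed substrate has a half-life of 58 d by the first step, against a run of 3.0 h. The substrates' relaxation half-life there is 189 h, and 99.8 % of the left-handed substrate stands at the end. Read back from eta, the partner's share is 0.956 %, against our 0.961 %. In theta the flask gives 5.90 %, and the left-handed substrate ends at 86 % of its charge.

All constants were chosen freely; the flask was simulated.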